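A direct plan would start from kaempferol (A1): benzylate O7 and O4' and methylate O3 to give A2, esterify the chelated 5-OH as its propiolate A3, close a 2-pyranone onto C6 by palladium-catalysed hydroarylation in strong acid (A4), hydrogenate to the debenzylated dihydro lactone A5, and open the lactone with an excess of a methyl Grignard reagent.
Its weakest steps would be:
- Differentiating the four hydroxyls of A1 (7,4'-dibenzylation, then 3-O-methylation): two steps that build nothing and rest on small acidity differences among O3, O7 and O4'.
- The hydroarylation that makes the C6–C bond (A3 to A4): the carbonyl-deactivated ring A of a chromone must attack a metal-bound ynoate in CF3CO2H, where the aryl ester and the benzyl ethers are acid-labile.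
- The final double Grignard addition to A5: it runs on a free triphenol next to a conjugated pyranone carbonyl, needs a large excess, and puts the finished core at risk in the last step.

**Retrosynthetic overview**
Ring A is cut at C7–C8 and C5–C6. C7, C6 and the whole 3-hydroxy-3-methylbutyl chain with its tertiary oxygen are the seven carbons and the ring oxygen of 6,6-dimethyloxan-2-one; C5 is an ester carbon and C8 a methyl group on a preformed ring C.
Ring C is made first, in two steps, as the 2-aryl-3-methoxy-4-pyranone 6 (a masked 1,3,5-triketone) that already carries ring B, the 3-OMe, the O1–C8a bond, the C8 methyl and the C4a ester.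
Ring A closes last in one operation: the C8 methyl carbanion is acylated by the lactone and C6 then closes onto the ester (a polyketide-type Claisen fold), so 5-OH, 7-OH and the side-chain carbinol appear free.
By design no hydroxyl has to be differentiated (the 3-OMe is bought in; one benzyl on O4' is the only protecting group), the 6- versus 8-position question cannot arise because O1–C8a exists before ring A, and no organometallic reagent or acid meets the finished flavone.

Key step: step 4

Remark on the chemistry: the target has no stereocentre; the C=C geometry of the push–pull alkenes 3 and 5 and the enolizable CH(OMe) of 5 are lost in step 2, and the hemiketal carbon of 11 is lost on ring opening.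

Step 1
Reactants: 1 methyl 4-methoxy-3-oxobutanoate; 2 1,1-dimethoxy-N,N-dimethylethanamine (N,N-dimethylacetamide dimethyl acetal)
Product: 3 methyl 2-[1-(dimethylamino)ethylidene]-4-methoxy-3-oxobutanoate
Conditions: 2 (1.2 equiv), toluene, 60 °C
Reagents that add atoms: N,N-dimethylacetamide dimethyl acetal, CC(OC)(OC)N(C)C
Why: Amide acetal condensation with the active methylene group of a beta-keto ester (the acetamide analogue of the usual formamide acetal condensation), in which the enol of 1 attacks the amidinium ion from 2 and two molecules of methanol are lost; only C2 of 1 is doubly activated, the limited excess and mild temperature should keep the C4 methylene untouched, and the product is a push–pull alkene without fixed geometry or stereocentre.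

Step 2
Reactants: 3 methyl 2-[1-(dimethylamino)ethylidene]-4-methoxy-3-oxobutanoate; 4 4-(benzyloxy)benzoyl chloride
Product: 6 methyl 6-[4-(benzyloxy)phenyl]-5-methoxy-2-methyl-4-oxo-4H-pyran-3-carboxylate, via aroylated enaminone 5 (not isolated)
Conditions: LiN(SiMe3)2 (2.2 equiv), THF, −78 °C; 4 (1.05 equiv), −78 to −20 °C; then 2 M aq. HCl, rt
Reagents that add atoms: 4-(benzyloxy)benzoyl chloride, O=C(Cl)c1ccc(OCc2ccccc2)cc1
Why: Kinetic deprotonation of the vinylogous amide at the ketone-side CH2OMe carbon (not at the enamine methyl group), C-aroylation of the lithium enolate (the second equivalent of base takes up the acidic diketone proton), and acid-induced addition–elimination of the aryl ketone enol oxygen at the enamine carbon with loss of dimethylamine, which is the known way from beta-keto ester enaminones to 3-alkoxy-4-pyranone carboxylates; the methyl ester and the benzyl ether should survive, and the stereocentre of 5 disappears on ring closure.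

Step 3
Reactants: 7 methyl 5-oxohexanoate; 8 methylmagnesium bromide
Product: 10 6,6-dimethyloxan-2-one, via hydroxy ester alkoxide 9 (not isolated)
Conditions: MeMgBr (1.05 equiv), THF, −40 °C; then 1 M aq. HCl, rt
Reagents that add atoms: methylmagnesium bromide, C[Mg]Br
Why: Chemoselective Grignard addition to the ketone of a keto ester at low temperature, followed by lactonization of the tertiary alkoxide onto the methyl ester (helped by the gem-dimethyl group); no stereocentre is formed.

Step 4
Reactants: 6 methyl 6-[4-(benzyloxy)phenyl]-5-methoxy-2-methyl-4-oxo-4H-pyran-3-carboxylate; 10 6,6-dimethyloxan-2-one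
Product: 13 2-[4-(benzyloxy)phenyl]-5,7-dihydroxy-6-(3-hydroxy-3-methylbutyl)-3-methoxy-4H-chromen-4-one, via lactol adduct 11 (not isolated), via keto ester 12 (not isolated)
Conditions: LiN(i-Pr)2 (1.1 equiv), THF, −78 °C; 10 (1.2 equiv), −78 to −40 °C; LiN(i-Pr)2 (2.5 equiv), −78 °C to rt; then 1 M aq. HCl to pH 5, 0 °C
Reagents that add atoms: 6,6-dimethyloxan-2-one, CC1(C)CCCC(=O)O1
Why: Proposed new method: the amide base should deprotonate the C2 methyl group of 6 (vinylogously activated by the C4 ketone and the C3 ester), and the lithium dienolate should add to the lactone carbonyl of 10 to give the cyclic lithium hemiketal 11, which should persist at low temperature so that no acidic ketone quenches unreacted carbanion; with more base and warming 11 opens to keto ester 12, which is deprotonated at C8 and then at the chain-side methylene (the future C6), and this carbanion attacks the neighbouring ester, methoxide leaves, and the cyclic triketone enolizes to the aromatic 5,7-diphenoxide, which makes the sequence irreversible. The closest known reaction types are the acylation of lateral carbanions of ortho-toluates and 2-methyl-4-pyranones with esters and lactones, and the base-induced Claisen cyclization of 2-(2-oxoalkyl)benzoates to naphthalene-1,3-diols in biomimetic polyketide synthesis; here both run on a 4-pyranone-3-carboxylate acting as a masked 1,3,5-triketone. Ring A closes in the 6-exo-trig mode at the ester carbon (C5–C6 bond) after the intermolecular C7–C8 bond. No stereocentre is formed. The step needs C-acylation at the methyl group instead of addition of base or carbanion to C2 or C6 of the pyranone (hindered amide base, low temperature, high kinetic acidity of the methyl group), and C- instead of O-closure of the keto ester (the carbon terminus of the dianion is its most nucleophilic site, and an enol lactone formed through oxygen would be reopened by methoxide and drained to the aromatic product). The position of the chain is not a selectivity question, because O1–C8a is already in place, so the lactone alpha-carbon can only become C6 and the lactone ring oxygen is released as the tertiary hydroxyl.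

Step 5
Reactants: 13 2-[4-(benzyloxy)phenyl]-5,7-dihydroxy-6-(3-hydroxy-3-methylbutyl)-3-methoxy-4H-chromen-4-one
Product: 14 topazolin hydrate
Conditions: H2 (1 atm), 10% Pd/C, EtOAc/MeOH, rt
Reagents that add atoms: none
Why: Hydrogenolysis of the single aryl benzyl ether over Pd/C under neutral conditions, which should leave the tetrasubstituted C2=C3 bond of the 4-pyranone and the tertiary alcohol untouched and avoids any acid that could close the carbinol onto O5 or O7; no stereocentre is present.

**Compound list**
1 | methyl 4-methoxy-3-oxobutanoate (methyl 4-methoxyacetoacetate) | COCC(=O)CC(=O)OC | starting material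
2 | 1,1-dimethoxy-N,N-dimethylethanamine (N,N-dimethylacetamide dimethyl acetal) | CC(OC)(OC)N(C)C | starting material
3 | methyl 2-[1-(dimethylamino)ethylidene]-4-methoxy-3-oxobutanoate (push–pull enaminone, C=C geometry not fixed) | COCC(=O)C(=C(C)N(C)C)C(=O)OC | intermediate
4 | 4-(benzyloxy)benzoyl chloride | O=C(Cl)c1ccc(OCc2ccccc2)cc1 | starting material
5 | methyl 5-[4-(benzyloxy)phenyl]-2-[1-(dimethylamino)ethylidene]-4-methoxy-3,5-dioxopentanoate (racemic and enolized at C4; not isolated) | COC(C(=O)c1ccc(OCc2ccccc2)cc1)C(=O)C(=C(C)N(C)C)C(=O)OC | intermediate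
6 | methyl 6-[4-(benzyloxy)phenyl]-5-methoxy-2-methyl-4-oxo-4H-pyran-3-carboxylate (ring C with ring B; key-step precursor) | COC(=O)c1c(C)oc(-c2ccc(OCc3ccccc3)cc2)c(OC)c1=O | intermediate
7 | methyl 5-oxohexanoate | CC(=O)CCCC(=O)OC | starting material
8 | methylmagnesium bromide | C[Mg]Br | starting material
9 | methyl 5-hydroxy-5-methylhexanoate (present as its bromomagnesium alkoxide; not isolated) | CC(C)(O)CCCC(=O)OC | intermediate
10 | 6,6-dimethyloxan-2-one | CC1(C)CCCC(=O)O1 | intermediate
11 | methyl 6-[4-(benzyloxy)phenyl]-2-[(2-hydroxy-6,6-dimethyloxan-2-yl)methyl]-5-methoxy-4-oxo-4H-pyran-3-carboxylate (racemic lactol, present as its lithium alkoxide; not isolated) | COC(=O)c1c(CC2(O)CCCC(C)(C)O2)oc(-c2ccc(OCc3ccccc3)cc2)c(OC)c1=O | intermediate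
12 | methyl 6-[4-(benzyloxy)phenyl]-2-(6-hydroxy-6-methyl-2-oxoheptyl)-5-methoxy-4-oxo-4H-pyran-3-carboxylate (present as its lithium salts; not isolated) | COC(=O)c1c(CC(=O)CCCC(C)(C)O)oc(-c2ccc(OCc3ccccc3)cc2)c(OC)c1=O | intermediate
13 | 2-[4-(benzyloxy)phenyl]-5,7-dihydroxy-6-(3-hydroxy-3-methylbutyl)-3-methoxy-4H-chromen-4-one | COc1c(-c2ccc(OCc3ccccc3)cc2)oc2cc(O)c(CCC(C)(C)O)c(O)c2c1=O | intermediate
14 | topazolin hydrate (5,7-dihydroxy-6-(3-hydroxy-3-methylbutyl)-2-(4-hydroxyphenyl)-3-methoxy-4H-chromen-4-one; no stereocentre) | COc1c(-c2ccc(O)cc2)oc2cc(O)c(CCC(C)(C)O)c(O)c2c1=O | target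

**Step count**
Total: 5 steps. Longest linear sequence: 4 steps (steps 1, 2, 4, 5); step 3 is a one-step side branch.

**Steps most likely to fail**

Step 4 (proposed new method). Three things may go wrong: the lateral carbanion or the amide base may add in conjugate fashion to C2 or C6 of a second pyranone; the hemiketal may collapse early, so that the acidic ketone quenches unreacted carbanion; or the keto ester may close through oxygen or not at all, because the ester is deactivated inside the extended enolate. The fallback uses known chemistry only, with ring A bought in and the chain added last; it sets out from 4 and comes back to the route at 14. Allan–Robinson condensation of 2-methoxy-1-(2,4,6-trihydroxyphenyl)ethanone with the anhydride prepared from 4 (potassium 4-(benzyloxy)benzoate, 170 °C; then KOH, aq. EtOH to cleave the aroyl esters) should give 2-[4-(benzyloxy)phenyl]-5,7-dihydroxy-3-methoxy-4H-chromen-4-one F1. Silylation of the non-chelated 7-OH (t-BuMe2SiCl, imidazole, DMF) should give 2-[4-(benzyloxy)phenyl]-7-[(tert-butyldimethylsilyl)oxy]-5-hydroxy-3-methoxy-4H-chromen-4-one F2. Iodination ortho to the chelated 5-OH (BnMe3N ICl2, CaCO3, CH2Cl2/MeOH) should give the 6-iodo compound F3. Heck coupling with 2-methylbut-3-en-2-ol (Pd(OAc)2, Bu4NCl, NaHCO3, DMF, 80 °C) should give the (E)-6-(3-hydroxy-3-methylbut-1-enyl) silyl ether F4, and Bu4NF/AcOH its free 7-phenol F5. Hydrogen over Pd/C in neutral EtOAc then saturates the alkene and removes the benzyl group to give 14.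

Step 2. The base may deprotonate the enamine methyl group (the thermodynamic site) instead of the CH2OMe carbon, the enolate may be aroylated on oxygen, or the ring may close onto the ester carbonyl (2-pyranone) instead of the enamine carbon. The fallback reverses the order of bond formation so that only one carbon can be aroylated; it sets out from 1 and comes back at 6. The dianion of 1 (NaH, then n-BuLi, THF, 0 °C) is acylated at C4 with methyl 4-(benzyloxy)benzoate to give methyl 5-[4-(benzyloxy)phenyl]-4-methoxy-3,5-dioxopentanoate F6. Condensation of the C2 methylene of F6 with 2 then gives 5, which closes to 6 on acidification as in step 2.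

Step 3. The lactone formed in the flask from the alkoxide may compete with the ketone for the Grignard reagent and be over-alkylated to a diol. The fallback sets out from 8 and comes back at 10. Glutaric anhydride is treated with 8 (2.2 equiv, THF, −20 °C to rt); the magnesium carboxylate formed on ring opening is inert to the reagent, so addition stops at 5-hydroxy-5-methylhexanoic acid F7 after acidification. F7 lactonizes to 10 (cat. TsOH, toluene, azeotropic removal of water).

**Further compounds**
F1 | step 4 | 2-[4-(benzyloxy)phenyl]-5,7-dihydroxy-3-methoxy-4H-chromen-4-one | COc1c(-c2ccc(OCc3ccccc3)cc2)oc2cc(O)cc(O)c2c1=O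
F2 | step 4 | 2-[4-(benzyloxy)phenyl]-7-[(tert-butyldimethylsilyl)oxy]-5-hydroxy-3-methoxy-4H-chromen-4-one | COc1c(-c2ccc(OCc3ccccc3)cc2)oc2cc(O[Si](C)(C)C(C)(C)C)cc(O)c2c1=O
F3 | step 4 | 2-[4-(benzyloxy)phenyl]-7-[(tert-butyldimethylsilyl)oxy]-5-hydroxy-6-iodo-3-methoxy-4H-chromen-4-one | COc1c(-c2ccc(OCc3ccccc3)cc2)oc2cc(O[Si](C)(C)C(C)(C)C)c(I)c(O)c2c1=O
F4 | step 4 | 2-[4-(benzyloxy)phenyl]-7-[(tert-butyldimethylsilyl)oxy]-5-hydroxy-6-[(E)-3-hydroxy-3-methylbut-1-enyl]-3-methoxy-4H-chromen-4-one | COc1c(-c2ccc(OCc3ccccc3)cc2)oc2cc(O[Si](C)(C)C(C)(C)C)c(/C=C/C(C)(C)O)c(O)c2c1=O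
F5 | step 4 | 2-[4-(benzyloxy)phenyl]-5,7-dihydroxy-6-[(E)-3-hydroxy-3-methylbut-1-enyl]-3-methoxy-4H-chromen-4-one | COc1c(-c2ccc(OCc3ccccc3)cc2)oc2cc(O)c(/C=C/C(C)(C)O)c(O)c2c1=O
F6 | step 2 | methyl 5-[4-(benzyloxy)phenyl]-4-methoxy-3,5-dioxopentanoate (racemic, enolizable) | COC(C(=O)c1ccc(OCc2ccccc2)cc1)C(=O)CC(=O)OC
F7 | step 3 | 5-hydroxy-5-methylhexanoic acid | CC(C)(O)CCCC(=O)O
A1 | direct plan | kaempferol | O=c1c(O)c(-c2ccc(O)cc2)oc2cc(O)cc(O)c12
A2 | direct plan | 7-(benzyloxy)-2-[4-(benzyloxy)phenyl]-5-hydroxy-3-methoxy-4H-chromen-4-one | COc1c(-c2ccc(OCc3ccccc3)cc2)oc2cc(OCc3ccccc3)cc(O)c2c1=O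
A3 | direct plan | 7-(benzyloxy)-2-[4-(benzyloxy)phenyl]-3-methoxy-4-oxo-4H-chromen-5-yl prop-2-ynoate | C#CC(=O)Oc1cc(OCc2ccccc2)cc2oc(-c3ccc(OCc4ccccc4)cc3)c(OC)c(=O)c12
A4 | direct plan | 5-(benzyloxy)-8-[4-(benzyloxy)phenyl]-9-methoxy-2H,10H-pyrano[2,3-f]chromene-2,10-dione | COc1c(-c2ccc(OCc3ccccc3)cc2)oc2cc(OCc3ccccc3)c3ccc(=O)oc3c2c1=O
A5 | direct plan | 5-hydroxy-8-(4-hydroxyphenyl)-9-methoxy-3,4-dihydro-2H,10H-pyrano[2,3-f]chromene-2,10-dione | COc1c(-c2ccc(O)cc2)oc2cc(O)c3CCC(=O)Oc3c2c1=O
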